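Ring A (C1 OH, C2 O‑aryl, C3 Br, C4 H, C5 Br, C6 Br) is assembled from two three‑carbon chains instead of being carved out of an arene. Its C6–C1(O)–C2(OAr) segment is the methyl, carbonyl and aryloxymethylene carbon set of 1‑(2,4‑dibromophenoxy)propan‑2‑one. C3–C4–C5 is nitromalonaldehyde, whose central carbon puts a nitro group on C4. One double aldol condensation forms C2–C3 and C5–C6, closes ring A and sets the ring B ether next to the new hydroxyl, so no diaryl ether bond has to be forged. As an amine, the C4 nitrogen later steers bromine to C3 and C5 and is then excised, leaving C4–H.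

Key step: step 3

Remark on the chemistry: a free 4‑aminophenol is expected to be oxidised by bromine to a quinone imine. C6 is therefore brominated while the hydroxyl still directs (step 4), and the hydroxyl is carried as its methyl ether from step 5 to step 9.

Step 1
Reactants: 1 2,4‑dibromophenol; 2 chloroacetone
Product: 3 1‑(2,4‑dibromophenoxy)propan‑2‑one
Conditions: K2CO3, KI (cat.), acetone, reflux
Reagents that add atoms: none
Why: Williamson ether synthesis, in which the phenoxide formed by K2CO3 displaces halide from the activated α‑haloketone by SN2, assisted by in situ Finkelstein exchange with iodide.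

Step 2
Reactants: 4 mucobromic acid
Product: 5 sodium nitromalonaldehyde monohydrate
Conditions: NaNO2 (excess), H2O–EtOH, 50–55 °C; crystallise at 0 °C (small scale, behind a shield, not dried hot)
Reagents that add atoms: sodium nitrite [Na+].[O-]N=O; water O
Why: Standard nitrite degradation of a mucohalic acid (addition–elimination of nitrite at the bromo‑enal carbon, decarboxylation and replacement of the second bromine by oxygen) should give the delocalised nitromalonaldehyde anion, which crystallises as its impact‑ and heat‑sensitive sodium salt hydrate.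

Step 3
Reactants: 3 1‑(2,4‑dibromophenoxy)propan‑2‑one; 5 sodium nitromalonaldehyde monohydrate (slight excess)
Product: 7 2‑(2,4‑dibromophenoxy)‑4‑nitrophenol, via sodium nitrophenolate 6 (not isolated)
Conditions: NaOH (aq., ca. 1 equiv), EtOH–H2O, 0 °C → rt, several days; then HCl (aq.) to pH 2
Reagents that add atoms: none
Why: Hydroxide generates the enolates of 3; the more acidic aryloxymethylene carbon (or the methyl carbon, the order being immaterial) adds to one formyl group of the nitromalonaldehyde anion and loses water, the remaining α‑carbon then attacks the second formyl group intramolecularly, and a second dehydration with enolisation gives the aromatic nitrophenolate 6, which acid converts into 7. The closest known reaction is the classical condensation of sodium nitromalonaldehyde with ketones bearing two enolisable α‑carbons (acetone, alkyl methyl ketones) to give 4‑nitrophenols. Ring A is closed by a 6‑(enolexo)‑exo‑trig aldol addition, the two condensations forming C2–C3 and C5–C6. No stereocentre is created. The only selectivity needed is cross‑condensation over self‑aldolisation of 3, which the non‑enolisable, doubly electrophilic three‑carbon partner in slight excess and the irreversible aromatisation to a stabilised 4‑nitrophenolate should secure; regiochemistry cannot go astray because the carbonyl carbon must become C1, the aryloxy‑bearing carbon C2 and the nitro‑bearing carbon C4.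

Step 4
Reactants: 7 2‑(2,4‑dibromophenoxy)‑4‑nitrophenol
Product: 8 2‑bromo‑6‑(2,4‑dibromophenoxy)‑4‑nitrophenol
Conditions: Br2 (1.05 equiv), AcOH, rt
Reagents that add atoms: bromine BrBr
Why: Electrophilic aromatic bromination: C6 is the only free position ortho or para to the hydroxyl and is also meta to the nitro group, the nitro‑deactivated ring A should stop at the monobromide, and the doubly brominated ring B is too deactivated to compete.

Step 5
Reactants: 8 2‑bromo‑6‑(2,4‑dibromophenoxy)‑4‑nitrophenol
Product: 9 1‑bromo‑3‑(2,4‑dibromophenoxy)‑2‑methoxy‑5‑nitrobenzene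
Conditions: MeI, K2CO3, DMF, 40 °C
Reagents that add atoms: iodomethane CI
Why: Williamson O‑methylation of the acidic nitrophenoxide with an unhindered SN2 electrophile, masking the hydroxyl so that the later 4‑amino compound cannot be oxidised to a quinone imine.

Step 6
Reactants: 9 1‑bromo‑3‑(2,4‑dibromophenoxy)‑2‑methoxy‑5‑nitrobenzene
Product: 10 3‑bromo‑5‑(2,4‑dibromophenoxy)‑4‑methoxyaniline
Conditions: SnCl2·2H2O (5 equiv), EtOH–EtOAc, 70 °C; NaHCO3 (aq.) work‑up
Reagents that add atoms: none
Why: Chemoselective nitro‑to‑amine reduction by divalent tin chloride (SnCl2), a single‑electron/proton transfer sequence that leaves aryl bromides and the diaryl ether untouched, unlike catalytic hydrogenation.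

Step 7
Reactants: 10 3‑bromo‑5‑(2,4‑dibromophenoxy)‑4‑methoxyaniline
Product: 11 2,3,6‑tribromo‑5‑(2,4‑dibromophenoxy)‑4‑methoxyaniline
Conditions: Br2 (2.1 equiv), NaOAc, AcOH, 15 °C → rt
Reagents that add atoms: bromine BrBr
Why: Electrophilic aromatic bromination directed by the free amino group, whose para position is blocked by methoxy, so both ortho carbons (C3 and C5 of ring A) should be substituted, as in the 2,6‑dibromination of 4‑alkoxyanilines, while buffered stoichiometric bromine spares ring B.

Step 8
Reactants: 11 2,3,6‑tribromo‑5‑(2,4‑dibromophenoxy)‑4‑methoxyaniline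
Product: 13 1,2,5‑tribromo‑4‑(2,4‑dibromophenoxy)‑3‑methoxybenzene, via arenediazonium hydrogen sulfate 12 (not isolated)
Conditions: NaNO2, conc. H2SO4, AcOH, 0–5 °C; then H3PO2 (50% aq.), 0 °C → rt
Reagents that add atoms: none
Why: Diazotisation with nitrosylsulfuric acid (needed for a weakly basic 2,6‑dibromoaniline) followed by hydrodediazoniation, a radical‑chain reduction by hypophosphorous acid as used for 2,4,6‑trihaloanilines; chloride‑free acid avoids halide exchange on the diazonium ring.

Step 9
Reactants: 13 1,2,5‑tribromo‑4‑(2,4‑dibromophenoxy)‑3‑methoxybenzene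
Product: 15 2,3,5‑tribromo‑6‑(2,4‑dibromophenoxy)phenol (target), via aryloxydibromoborane 14 (not isolated)
Conditions: BBr3 (3 equiv), CH2Cl2, −78 °C → rt; then H2O
Reagents that add atoms: none
Why: Lewis‑acid demethylation of an aryl methyl ether: BBr3 coordinates the methoxy oxygen and bromide attacks the methyl carbon by SN2, whereas the diaryl ether has no sp3 carbon to attack and the aryl bromides are inert, as in the usual unmasking of methoxylated polybrominated diphenyl ethers.

Compound list
1 | 2,4‑dibromophenol | Oc1ccc(Br)cc1Br | starting material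
2 | chloroacetone (1‑chloropropan‑2‑one) | CC(=O)CCl | starting material
3 | 1‑(2,4‑dibromophenoxy)propan‑2‑one | CC(=O)COc1ccc(Br)cc1Br | intermediate
4 | mucobromic acid (3,4‑dibromo‑5‑hydroxyfuran‑2(5H)‑one) | OC1OC(=O)C(Br)=C1Br | starting material
5 | sodium nitromalonaldehyde monohydrate (sodium 2‑nitro‑3‑oxoprop‑1‑en‑1‑olate hydrate) | [Na+].[O-]C=C(C=O)[N+](=O)[O-].O | intermediate
6 | sodium 2‑(2,4‑dibromophenoxy)‑4‑nitrophenolate | [Na+].[O-]c1ccc(cc1Oc1ccc(Br)cc1Br)[N+](=O)[O-] | intermediate (not isolated)
7 | 2‑(2,4‑dibromophenoxy)‑4‑nitrophenol | Oc1ccc(cc1Oc1ccc(Br)cc1Br)[N+](=O)[O-] | intermediate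
8 | 2‑bromo‑6‑(2,4‑dibromophenoxy)‑4‑nitrophenol | Oc1c(Br)cc(cc1Oc1ccc(Br)cc1Br)[N+](=O)[O-] | intermediate
9 | 1‑bromo‑3‑(2,4‑dibromophenoxy)‑2‑methoxy‑5‑nitrobenzene | COc1c(Br)cc(cc1Oc1ccc(Br)cc1Br)[N+](=O)[O-] | intermediate
10 | 3‑bromo‑5‑(2,4‑dibromophenoxy)‑4‑methoxyaniline | COc1c(Br)cc(N)cc1Oc1ccc(Br)cc1Br | intermediate
11 | 2,3,6‑tribromo‑5‑(2,4‑dibromophenoxy)‑4‑methoxyaniline | COc1c(Br)c(Br)c(N)c(Br)c1Oc1ccc(Br)cc1Br | intermediate
12 | 2,3,6‑tribromo‑5‑(2,4‑dibromophenoxy)‑4‑methoxybenzenediazonium hydrogen sulfate | COc1c(Br)c(Br)c([N+]#N)c(Br)c1Oc1ccc(Br)cc1Br.OS(=O)(=O)[O-] | intermediate (not isolated)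
13 | 1,2,5‑tribromo‑4‑(2,4‑dibromophenoxy)‑3‑methoxybenzene | COc1c(Br)c(Br)cc(Br)c1Oc1ccc(Br)cc1Br | intermediate
14 | dibromo[2,3,5‑tribromo‑6‑(2,4‑dibromophenoxy)phenoxy]borane | BrB(Br)Oc1c(Br)c(Br)cc(Br)c1Oc1ccc(Br)cc1Br | intermediate (not isolated)
15 | 2,3,5‑tribromo‑6‑(2,4‑dibromophenoxy)phenol | Oc1c(Br)c(Br)cc(Br)c1Oc1ccc(Br)cc1Br | target

Total step count: 9. Longest linear sequence: 8 steps (1 → 3 → 7 → 8 → 9 → 10 → 11 → 13 → 15; the branch from 4 through 5 is equally long).

Steps most likely to fail

Step 3. The cross‑condensation may be slower than base degradation of the nitromalonaldehyde anion or self‑aldolisation of the ketone, so that little nitrophenolate forms. The fallback sets out from 1 and returns at 7. Copper‑mediated Chan–Lam O‑arylation of 2,4‑dibromophenol 1 with commercial (2‑methoxy‑5‑nitrophenyl)boronic acid (Cu(OAc)2, pyridine, 4 Å molecular sieves, CH2Cl2, air, rt) tolerates aryl bromides and should give 2‑(2,4‑dibromophenoxy)‑1‑methoxy‑4‑nitrobenzene F1. Cleavage of its methyl ether with HBr (48% aq.) in AcOH at reflux, which leaves the diaryl ether intact, should then deliver 7.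

Step 7. Bromine may oxidise the electron‑rich 4‑methoxyaniline at nitrogen with loss of the methyl group (quinone imine formation), or substitution may stall after the first bromine on the crowded ring. The fallback sets out from 8 and returns at 15, replacing the methyl ether by an electron‑poor sulfonate that cannot be lost oxidatively.
- MsCl and Et3N in CH2Cl2 at 0 °C should give 2‑bromo‑6‑(2,4‑dibromophenoxy)‑4‑nitrophenyl methanesulfonate F2.
- SnCl2·2H2O in EtOH at 70 °C should give 4‑amino‑2‑bromo‑6‑(2,4‑dibromophenoxy)phenyl methanesulfonate F3.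
- Br2 and NaOAc in AcOH should give 4‑amino‑2,3,5‑tribromo‑6‑(2,4‑dibromophenoxy)phenyl methanesulfonate F4.
- NaNO2 in H2SO4/AcOH should give 2,3,6‑tribromo‑5‑(2,4‑dibromophenoxy)‑4‑(methanesulfonyloxy)benzenediazonium hydrogen sulfate F5, which H3PO2 reduces to 2,3,5‑tribromo‑6‑(2,4‑dibromophenoxy)phenyl methanesulfonate F6.
- KOH in MeOH–H2O at 60 °C cleaves the sulfonate at sulfur to potassium 2,3,5‑tribromo‑6‑(2,4‑dibromophenoxy)phenolate F7, and aqueous HCl then liberates 15.

Step 8. Capture of the crowded diazonium ion by water, or attack at the methoxy‑bearing carbon para to it, may outrun hydrogen transfer from hypophosphorous acid. The fallback sets out from 11 and returns at 13. The diazonium salt 12, prepared as in step 8, is treated with aqueous KI; the fast iodo‑dediazoniation should give 1,2,4‑tribromo‑5‑(2,4‑dibromophenoxy)‑3‑iodo‑6‑methoxybenzene F8. Selective iodine–magnesium exchange with i‑PrMgCl·LiCl in THF at −78 °C (iodide exchanges far faster than bromide) should give [2,3,6‑tribromo‑5‑(2,4‑dibromophenoxy)‑4‑methoxyphenyl]magnesium chloride F9, which is protonated with MeOH at −78 °C to give 13.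

Further compounds
F1 | step 3 | 2‑(2,4‑dibromophenoxy)‑1‑methoxy‑4‑nitrobenzene | COc1ccc(cc1Oc1ccc(Br)cc1Br)[N+](=O)[O-]
F2 | step 7 | 2‑bromo‑6‑(2,4‑dibromophenoxy)‑4‑nitrophenyl methanesulfonate | CS(=O)(=O)Oc1c(Br)cc(cc1Oc1ccc(Br)cc1Br)[N+](=O)[O-]
F3 | step 7 | 4‑amino‑2‑bromo‑6‑(2,4‑dibromophenoxy)phenyl methanesulfonate | CS(=O)(=O)Oc1c(Br)cc(N)cc1Oc1ccc(Br)cc1Br
F4 | step 7 | 4‑amino‑2,3,5‑tribromo‑6‑(2,4‑dibromophenoxy)phenyl methanesulfonate | CS(=O)(=O)Oc1c(Br)c(Br)c(N)c(Br)c1Oc1ccc(Br)cc1Br
F5 | step 7 | 2,3,6‑tribromo‑5‑(2,4‑dibromophenoxy)‑4‑(methanesulfonyloxy)benzenediazonium hydrogen sulfate | CS(=O)(=O)Oc1c(Br)c(Br)c([N+]#N)c(Br)c1Oc1ccc(Br)cc1Br.OS(=O)(=O)[O-]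
F6 | step 7 | 2,3,5‑tribromo‑6‑(2,4‑dibromophenoxy)phenyl methanesulfonate | CS(=O)(=O)Oc1c(Br)c(Br)cc(Br)c1Oc1ccc(Br)cc1Br
F7 | step 7 | potassium 2,3,5‑tribromo‑6‑(2,4‑dibromophenoxy)phenolate | [K+].[O-]c1c(Br)c(Br)cc(Br)c1Oc1ccc(Br)cc1Br
F8 | step 8 | 1,2,4‑tribromo‑5‑(2,4‑dibromophenoxy)‑3‑iodo‑6‑methoxybenzene | COc1c(Br)c(Br)c(I)c(Br)c1Oc1ccc(Br)cc1Br
F9 | step 8 | [2,3,6‑tribromo‑5‑(2,4‑dibromophenoxy)‑4‑methoxyphenyl]magnesium chloride | COc1c(Br)c(Br)c([Mg]Cl)c(Br)c1Oc1ccc(Br)cc1Br
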